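**Plan**

- Numbering: lactone ring O1, C2–C6; side chain C1'–C21' with carbinols at C2', C4' and C6'.
- Cuts: ring C3=C4 (ring-closing metathesis) and the O1–C2 acyl bond (acrylate ester); then side-chain C3'–C4' (boron aldol), giving C18 aldehyde 4 and C7 methyl ketone 13.
- Enabling feature: C2' lies β to the oxygen-bearing ring carbon C6 and 1,3 to C4'. With C2' as a ketone, its C3' methyl is the enolisable site, the C6 ether oxygen steers the aldehyde face (1,5), and the C4'–O–B–O=C2' chelate steers hydride (1,3).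
- Forward: 4 (3 steps) and 13 (4 steps) are joined and reduced in one flask; acetonide, PMB removal, Mitsunobu acrylation, metathesis (the lactone, the only ring, is closed last) and global deprotection follow.
- Stereochemistry: C6' from Noyori hydrogenation; C6 bought as its epimer in (S)-epichlorohydrin; C4' and C2' relayed from it in the key step (1,5-anti, then 1,3-syn); C6 inverted to S in the Mitsunobu step, giving the all-syn array.

Key step: step 8

Remark: the target is read as (6S)-6-[(2R,4R,6R)-2,4,6-trihydroxyhenicosyl]-5,6-dihydro-2H-pyran-2-one, with all four C–O bonds syn along the chain. Compounds 1, 5, 6, 10 and 19 are taken as commercial. CIP descriptors of intermediates change with the protecting groups, so the SMILES are decisive. In the C25 intermediates, C4 = ring C6, C6 = C2', C8 = C4', C10 = C6'.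

**Route**

Step 1
Reactants: 1 methyl 3-oxooctadecanoate
Product: 2 methyl (3R)-3-hydroxyoctadecanoate
Conditions: RuCl2[(R)-BINAP] (0.5 mol%), H2 (50 atm), MeOH, 50 °C
Reagents that add atoms: none
Why: Noyori asymmetric hydrogenation of a β-keto ester, in which the (R)-BINAP–ruthenium chelate of the keto ester delivers hydride to one ketone face and sets C3 as R (the future C6').

Step 2
Reactants: 2 methyl (3R)-3-hydroxyoctadecanoate
Product: 3 methyl (3R)-3-[(tert-butyldimethylsilyl)oxy]octadecanoate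
Conditions: TBSCl, imidazole, DMF, rt
Reagents that add atoms: tert-butyldimethylsilyl chloride, CC(C)(C)[Si](C)(C)Cl
Why: Standard silylation of a secondary alcohol gives a robust ether that is only a weak stereodirector in the later boron aldol.

Step 3
Reactants: 3 methyl (3R)-3-[(tert-butyldimethylsilyl)oxy]octadecanoate
Product: 4 (3R)-3-[(tert-butyldimethylsilyl)oxy]octadecanal
Conditions: i-Bu2AlH (1.1 equiv), CH2Cl2, −78 °C; aq. Rochelle salt
Reagents that add atoms: none
Why: Partial ester reduction stops at the aluminium hemiacetal at −78 °C and releases the aldehyde on work-up without touching the stereocentre.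

Step 4
Reactants: 5 2-methyl-1,3-dithiane; 6 (S)-epichlorohydrin
Product: 9 (2S)-2-[(2-methyl-1,3-dithian-2-yl)methyl]oxirane, via 2-lithio-2-methyl-1,3-dithiane 7 (not isolated), via lithium chlorohydrin alkoxide 8 (not isolated)
Conditions: n-BuLi, THF, −30 °C; then 6, −78 → 0 °C
Reagents that add atoms: none
Why: Corey–Seebach umpolung, in which the lithiated dithiane opens the epoxide of 6 at its CH2 terminus and alkoxide 8 then displaces chloride, so the stereocentre is never touched and is carried into 9.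

Step 5
Reactants: 9 (2S)-2-[(2-methyl-1,3-dithian-2-yl)methyl]oxirane; 10 vinylmagnesium bromide
Product: 11 (2R)-1-(2-methyl-1,3-dithian-2-yl)pent-4-en-2-ol
Conditions: CH2=CHMgBr (1.5 equiv), CuI (10 mol%), THF, −40 → −20 °C; aq. quench
Reagents that add atoms: none
Why: Copper-catalysed Grignard opening of a terminal epoxide occurs at the unsubstituted carbon and gives the homoallylic alcohol with the stereocentre retained.

Step 6
Reactants: 11 (2R)-1-(2-methyl-1,3-dithian-2-yl)pent-4-en-2-ol
Product: 12 2-{(2R)-2-[(4-methoxybenzyl)oxy]pent-4-en-1-yl}-2-methyl-1,3-dithiane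
Conditions: NaH, 4-methoxybenzyl chloride, n-Bu4NI (cat.), THF/DMF, 0 °C → rt
Reagents that add atoms: 4-methoxybenzyl chloride, COc1ccc(CCl)cc1
Why: Williamson etherification installs the PMB ether, the Lewis-basic β-alkoxy director needed in the key step.

Step 7
Reactants: 12 2-{(2R)-2-[(4-methoxybenzyl)oxy]pent-4-en-1-yl}-2-methyl-1,3-dithiane
Product: 13 (4R)-4-[(4-methoxybenzyl)oxy]hept-6-en-2-one
Conditions: MeI, CaCO3, MeCN/H2O (9:1), 45 °C
Reagents that add atoms: water, O
Why: S-alkylative dithiane hydrolysis unmasks the methyl ketone under near-neutral conditions that spare the PMB ether and the alkene and do not cause β-elimination.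

Step 8
Reactants: 13 (4R)-4-[(4-methoxybenzyl)oxy]hept-6-en-2-one; 4 (3R)-3-[(tert-butyldimethylsilyl)oxy]octadecanal
Product: 16 (4R,6R,8S,10R)-10-[(tert-butyldimethylsilyl)oxy]-4-[(4-methoxybenzyl)oxy]pentacos-1-ene-6,8-diol, via dicyclohexylboron enolate 14 (not isolated), via dicyclohexylboron aldolate 15 (not isolated)
Conditions: 13 (1.2 equiv), (c-C6H11)2BCl, Et3N, Et2O, 0 °C; 4, −78 → −20 °C; LiBH4 (THF), −78 °C; then MeOH, pH 7 buffer, 30% H2O2, 0 °C
Reagents that add atoms: none
Why: (c-C6H11)2BCl/Et3N enolises the methyl group of 13 to boron enolate 14, which adds to aldehyde 4 through a six-membered cyclic boron transition state in which a formyl C–H···O contact to the C4 PMB ether oxygen fixes the enolate side chain, so the new C8 hydroxyl forms 1,5-anti to the C4 ether (Paterson-type 1,5-anti boron aldol of a β-alkoxy methyl ketone). The boron aldolate 15 is a six-membered O–B–O=C chelate that LiBH4 reduces by external hydride delivery, so the C6 carbinol forms 1,3-syn to C8 (in situ variant of the Narasaka–Prasad reduction). No ring of the target is closed here; the only rings are the transient boron chelates. C8 is controlled by the C4 stereocentre and C6 by C8, so one bought stereocentre sets two others in the same flask in which the C25 chain is completed. The step needs the enolate-side bias to override the β-silyloxy stereocentre of 4, which should hold because closed boron transition states show only weak 1,3-induction from β-silyloxy aldehydes while a PMB ether is a strong 1,5-director. It also needs the ketone to be reduced only as its chelate, which the pre-formed aldolate and −78 °C should secure.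

Step 9
Reactants: 16 (4R,6R,8S,10R)-10-[(tert-butyldimethylsilyl)oxy]-4-[(4-methoxybenzyl)oxy]pentacos-1-ene-6,8-diol
Product: 17 tert-butyl({(2R)-1-[(4S,6S)-6-{(2R)-2-[(4-methoxybenzyl)oxy]pent-4-en-1-yl}-2,2-dimethyl-1,3-dioxan-4-yl]heptadecan-2-yl}oxy)dimethylsilane
Conditions: Me2C(OMe)2, PPTS (10 mol%), CH2Cl2, rt
Reagents that add atoms: 2,2-dimethoxypropane, COC(C)(C)OC
Why: Transketalisation of the syn-1,3-diol gives the cis-4,6-disubstituted 1,3-dioxane with both substituents equatorial, and PPTS leaves the TBS and PMB ethers intact.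

Step 10
Reactants: 17 tert-butyl({(2R)-1-[(4S,6S)-6-{(2R)-2-[(4-methoxybenzyl)oxy]pent-4-en-1-yl}-2,2-dimethyl-1,3-dioxan-4-yl]heptadecan-2-yl}oxy)dimethylsilane
Product: 18 (2R)-1-[(4S,6S)-6-{(2R)-2-[(tert-butyldimethylsilyl)oxy]heptadecyl}-2,2-dimethyl-1,3-dioxan-4-yl]pent-4-en-2-ol
Conditions: DDQ, CH2Cl2/pH 7 buffer (10:1), 0 °C → rt
Reagents that add atoms: none
Why: Oxidative PMB ether cleavage by DDQ proceeds through the benzylic oxocarbenium ion and its hydrolysis, and the buffered medium protects the acetonide and the silyl ether.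

Step 11
Reactants: 18 (2R)-1-[(4S,6S)-6-{(2R)-2-[(tert-butyldimethylsilyl)oxy]heptadecyl}-2,2-dimethyl-1,3-dioxan-4-yl]pent-4-en-2-ol; 19 acrylic acid
Product: 20 (2S)-1-[(4R,6S)-6-{(2R)-2-[(tert-butyldimethylsilyl)oxy]heptadecyl}-2,2-dimethyl-1,3-dioxan-4-yl]pent-4-en-2-yl prop-2-enoate
Conditions: PPh3, DIAD, THF, −20 °C → rt
Reagents that add atoms: none
Why: Mitsunobu esterification, in which acrylate displaces the alkoxyphosphonium of 18 by SN2 with inversion, turns the directing (R) carbinol into the (S) acrylate required for the all-syn target.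

Step 12
Reactants: 20 (2S)-1-[(4R,6S)-6-{(2R)-2-[(tert-butyldimethylsilyl)oxy]heptadecyl}-2,2-dimethyl-1,3-dioxan-4-yl]pent-4-en-2-yl prop-2-enoate
Product: 21 (6S)-6-{[(4R,6S)-6-{(2R)-2-[(tert-butyldimethylsilyl)oxy]heptadecyl}-2,2-dimethyl-1,3-dioxan-4-yl]methyl}-5,6-dihydro-2H-pyran-2-one
Conditions: second-generation Grubbs catalyst RuCl2(=CHPh)(PCy3)(H2IMes) (5 mol%), CH2Cl2 (0.003 M), 40 °C
Reagents that add atoms: none
Why: Ring-closing metathesis of the acrylate with the terminal alkene closes the six-membered α,β-unsaturated lactone, with the cis ring alkene enforced by ring size and ethene lost as the driving force.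

Step 13
Reactants: 21 (6S)-6-{[(4R,6S)-6-{(2R)-2-[(tert-butyldimethylsilyl)oxy]heptadecyl}-2,2-dimethyl-1,3-dioxan-4-yl]methyl}-5,6-dihydro-2H-pyran-2-one
Product: 22 (6S)-6-[(2R,4R,6R)-2,4,6-trihydroxyhenicosyl]-5,6-dihydro-2H-pyran-2-one
Conditions: 48% aq. HF, MeCN, 0 °C → rt
Reagents that add atoms: none
Why: Acidic global deprotection, in which HF cleaves the Si–O bond and the aqueous acid hydrolyses the acetonide, should leave the conjugated lactone intact under these mild, non-basic conditions.

**Compound list**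

1 | methyl 3-oxooctadecanoate | CCCCCCCCCCCCCCCC(=O)CC(=O)OC | starting material
2 | methyl (3R)-3-hydroxyoctadecanoate | CCCCCCCCCCCCCCC[C@@H](O)CC(=O)OC | intermediate
3 | methyl (3R)-3-[(tert-butyldimethylsilyl)oxy]octadecanoate | CCCCCCCCCCCCCCC[C@@H](O[Si](C)(C)C(C)(C)C)CC(=O)OC | intermediate
4 | (3R)-3-[(tert-butyldimethylsilyl)oxy]octadecanal | CCCCCCCCCCCCCCC[C@@H](O[Si](C)(C)C(C)(C)C)CC=O | intermediate
5 | 2-methyl-1,3-dithiane | CC1SCCCS1 | starting material
6 | (S)-epichlorohydrin, (2S)-2-(chloromethyl)oxirane | ClC[C@@H]1CO1 | starting material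
7 | 2-lithio-2-methyl-1,3-dithiane | [Li]C1(C)SCCCS1 | intermediate
8 | lithium (2S)-1-chloro-3-(2-methyl-1,3-dithian-2-yl)propan-2-olate | CC1(C[C@H](O[Li])CCl)SCCCS1 | intermediate
9 | (2S)-2-[(2-methyl-1,3-dithian-2-yl)methyl]oxirane | CC1(C[C@H]2CO2)SCCCS1 | intermediate
10 | vinylmagnesium bromide | C=C[Mg]Br | starting material
11 | (2R)-1-(2-methyl-1,3-dithian-2-yl)pent-4-en-2-ol | CC1(C[C@H](O)CC=C)SCCCS1 | intermediate
12 | 2-{(2R)-2-[(4-methoxybenzyl)oxy]pent-4-en-1-yl}-2-methyl-1,3-dithiane | CC1(C[C@H](OCc2ccc(OC)cc2)CC=C)SCCCS1 | intermediate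
13 | (4R)-4-[(4-methoxybenzyl)oxy]hept-6-en-2-one | CC(=O)C[C@H](OCc1ccc(OC)cc1)CC=C | intermediate
14 | (4R)-2-[(dicyclohexylboranyl)oxy]-4-[(4-methoxybenzyl)oxy]hepta-1,6-diene (boron enolate) | C=C(OB(C1CCCCC1)C1CCCCC1)C[C@H](OCc1ccc(OC)cc1)CC=C | intermediate
15 | (4R,8R,10R)-10-[(tert-butyldimethylsilyl)oxy]-8-[(dicyclohexylboranyl)oxy]-4-[(4-methoxybenzyl)oxy]pentacos-1-en-6-one (boron aldolate) | CCCCCCCCCCCCCCC[C@@H](O[Si](C)(C)C(C)(C)C)C[C@@H](OB(C1CCCCC1)C1CCCCC1)CC(=O)C[C@H](OCc1ccc(OC)cc1)CC=C | intermediate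
16 | (4R,6R,8S,10R)-10-[(tert-butyldimethylsilyl)oxy]-4-[(4-methoxybenzyl)oxy]pentacos-1-ene-6,8-diol | CCCCCCCCCCCCCCC[C@@H](O[Si](C)(C)C(C)(C)C)C[C@@H](O)C[C@@H](O)C[C@H](OCc1ccc(OC)cc1)CC=C | intermediate
17 | tert-butyl({(2R)-1-[(4S,6S)-6-{(2R)-2-[(4-methoxybenzyl)oxy]pent-4-en-1-yl}-2,2-dimethyl-1,3-dioxan-4-yl]heptadecan-2-yl}oxy)dimethylsilane | CCCCCCCCCCCCCCC[C@@H](O[Si](C)(C)C(C)(C)C)C[C@@H]1C[C@H](C[C@H](OCc2ccc(OC)cc2)CC=C)OC(C)(C)O1 | intermediate
18 | (2R)-1-[(4S,6S)-6-{(2R)-2-[(tert-butyldimethylsilyl)oxy]heptadecyl}-2,2-dimethyl-1,3-dioxan-4-yl]pent-4-en-2-ol | CCCCCCCCCCCCCCC[C@@H](O[Si](C)(C)C(C)(C)C)C[C@@H]1C[C@H](C[C@H](O)CC=C)OC(C)(C)O1 | intermediate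
19 | acrylic acid | C=CC(=O)O | starting material
20 | (2S)-1-[(4R,6S)-6-{(2R)-2-[(tert-butyldimethylsilyl)oxy]heptadecyl}-2,2-dimethyl-1,3-dioxan-4-yl]pent-4-en-2-yl prop-2-enoate | CCCCCCCCCCCCCCC[C@@H](O[Si](C)(C)C(C)(C)C)C[C@@H]1C[C@H](C[C@@H](OC(=O)C=C)CC=C)OC(C)(C)O1 | intermediate
21 | (6S)-6-{[(4R,6S)-6-{(2R)-2-[(tert-butyldimethylsilyl)oxy]heptadecyl}-2,2-dimethyl-1,3-dioxan-4-yl]methyl}-5,6-dihydro-2H-pyran-2-one | CCCCCCCCCCCCCCC[C@@H](O[Si](C)(C)C(C)(C)C)C[C@@H]1C[C@H](C[C@@H]2CC=CC(=O)O2)OC(C)(C)O1 | intermediate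
22 | (6S)-6-[(2R,4R,6R)-2,4,6-trihydroxyhenicosyl]-5,6-dihydro-2H-pyran-2-one | CCCCCCCCCCCCCCC[C@@H](O)C[C@@H](O)C[C@@H](O)C[C@@H]1CC=CC(=O)O1 | target

**Count and risks**

Total step count: 13. Longest linear sequence: 10 steps (steps 4–13, from 5 and 6 to 22).

Steps most likely to fail:

Step 8. The facial selectivity of the enolate addition may erode if the β-silyloxy stereocentre of the aldehyde opposes the 1,5-anti bias, and hydride delivery may partly bypass the boron chelate. The fallback replaces the single substrate-controlled flask by reagent-controlled double stereodifferentiation and a separate directed reduction. It sets out from 13 and 4: 13 is enolised with (+)-B-chlorodiisopinocampheylborane, (+)-(Ipc)2BCl, and Et3N in Et2O, whose si-face preference towards the aldehyde is expected to reinforce the 1,5-anti sense. Addition of 4 at −78 °C and oxidative work-up should give (4R,8R,10R)-10-[(tert-butyldimethylsilyl)oxy]-8-hydroxy-4-[(4-methoxybenzyl)oxy]pentacos-1-en-6-one F1, which can be freed from its C8 epimer by chromatography. Hydroxyl-directed Narasaka–Prasad reduction of F1 (Et2BOMe, NaBH4, THF/MeOH, −78 °C) comes back to the route at 16.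

Step 11. Triphenylphosphine may add to acrylic acid in conjugate fashion and the acid may oligomerise faster than the alkoxyphosphonium is displaced, or elimination may compete with inversion. The fallback separates the inversion from the installation of the acrylate and sets out from 18. Mitsunobu reaction with 4-nitrobenzoic acid (PPh3, DIAD, toluene) should give the inverted ester (2S)-1-[(4R,6S)-6-{(2R)-2-[(tert-butyldimethylsilyl)oxy]heptadecyl}-2,2-dimethyl-1,3-dioxan-4-yl]pent-4-en-2-yl 4-nitrobenzoate F2. Methanolysis (K2CO3, MeOH) should give the epimeric alcohol (2S)-1-[(4S,6S)-6-{(2R)-2-[(tert-butyldimethylsilyl)oxy]heptadecyl}-2,2-dimethyl-1,3-dioxan-4-yl]pent-4-en-2-ol F3. Acylation of F3 with acryloyl chloride (Et3N, DMAP cat., CH2Cl2, 0 °C) comes back to the route at 20.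

Step 13. The liberated C2' hydroxyl may add in conjugate fashion to the unsaturated lactone, or the lactone may open while the acetonide is hydrolysed. The fallback changes the order of events so that the lactone never meets acid, and sets out from 20. Aqueous HF in MeCN at 0 °C removes the silyl ether and the acetonide first and should give (4S,6R,8R,10R)-6,8,10-trihydroxypentacos-1-en-4-yl prop-2-enoate F4, which is kept cold and used at once to limit acyl migration. Ring-closing metathesis of the free triol F4 (RuCl2(=CHPh)(PCy3)(H2IMes), CH2Cl2, 40 °C) then closes the lactone last under neutral conditions and comes back to the route at 22.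

**Further compounds**

F1 | step 8 | (4R,8R,10R)-10-[(tert-butyldimethylsilyl)oxy]-8-hydroxy-4-[(4-methoxybenzyl)oxy]pentacos-1-en-6-one | CCCCCCCCCCCCCCC[C@@H](O[Si](C)(C)C(C)(C)C)C[C@@H](O)CC(=O)C[C@H](OCc1ccc(OC)cc1)CC=C
F2 | step 11 | (2S)-1-[(4R,6S)-6-{(2R)-2-[(tert-butyldimethylsilyl)oxy]heptadecyl}-2,2-dimethyl-1,3-dioxan-4-yl]pent-4-en-2-yl 4-nitrobenzoate | CCCCCCCCCCCCCCC[C@@H](O[Si](C)(C)C(C)(C)C)C[C@@H]1C[C@H](C[C@@H](OC(=O)c2ccc(cc2)[N+](=O)[O-])CC=C)OC(C)(C)O1
F3 | step 11 | (2S)-1-[(4S,6S)-6-{(2R)-2-[(tert-butyldimethylsilyl)oxy]heptadecyl}-2,2-dimethyl-1,3-dioxan-4-yl]pent-4-en-2-ol | CCCCCCCCCCCCCCC[C@@H](O[Si](C)(C)C(C)(C)C)C[C@@H]1C[C@H](C[C@@H](O)CC=C)OC(C)(C)O1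
F4 | step 13 | (4S,6R,8R,10R)-6,8,10-trihydroxypentacos-1-en-4-yl prop-2-enoate | CCCCCCCCCCCCCCC[C@@H](O)C[C@@H](O)C[C@@H](O)C[C@@H](OC(=O)C=C)CC=C
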